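**Plan**

- Feature: in the 1,2-dioxane, C4 and C5 are the only ring atoms without oxygen and sit side by side between C3 and C6. A C4=C5 double bond can therefore be the last ring bond made, by metathesis of two vinyl groups on a peroxide in which O1–O2, O2–C3 and O1–C6 already exist.
- Cuts, in retrosynthetic order: CO2H back to a CH2O-PMB ether; the C(sp)–C(sp2) bond of the enyne (terminal alkyne plus (E)-1-iodoundec-1-ene); the alkyne back to an aldehyde; C4–C5 (diene metathesis); C6–O1 (allylic hydroperoxide plus vinyl ketone dimethyl ketal); C3–O2 (secondary triflate plus a protected hydroperoxide).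
- Forward: the chiral-pool acetonide is taken to the triflate, the peroxide enters by SN2, and C1 is oxidised and methylenated to the vinyl group. The freed hydroperoxide is exchanged onto a vinyl ketal made from methoxyallene, and metathesis closes the only ring. Diimide saturates it, the C6 chain is carried to the alkyne, C6 is equilibrated, the enyne is coupled on, and the acid is made last.
- Stereochemistry: C3 comes from the (S) carbinol of the starting acetonide, inverted once in the SN2 step. C6 is settled by acid equilibration to the epimer with axial methoxy and both carbon chains equatorial. The (E) alkene comes from syn hydrozirconation of undec-1-yne.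

Key step: step 14

Remark on the chemistry: ring atoms are numbered O1, O2, C3 (the CH carbon), C4, C5, C6 (the methoxy ketal carbon) in every intermediate; PMB = 4-methoxybenzyl, TBS = tert-butyldimethylsilyl; the C3 descriptor reads R while its neighbour is a vinyl or ring sp2 carbon and S once C4 is saturated, by CIP ranking alone.

**Route**

Step 1
Reactants: 1 2-[(4S)-2,2-dimethyl-1,3-dioxolan-4-yl]ethan-1-ol (the 1,2-acetonide of (S)-butane-1,2,4-triol)
Product: 2 (4S)-4-{2-[(4-methoxybenzyl)oxy]ethyl}-2,2-dimethyl-1,3-dioxolane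
Conditions: NaH, PMBCl, Bu4NI (cat.), THF/DMF, 0 °C to rt
Reagents that add atoms: 4-methoxybenzyl chloride, COc1ccc(CCl)cc1
Why: Williamson etherification of the primary sodium alkoxide with a benzylic chloride; the acetonide and the stereocentre take no part.

Step 2
Reactants: 2 (4S)-4-{2-[(4-methoxybenzyl)oxy]ethyl}-2,2-dimethyl-1,3-dioxolane
Product: 3 (2S)-4-[(4-methoxybenzyl)oxy]butane-1,2-diol
Conditions: AcOH/H2O (4:1), 40 °C
Reagents that add atoms: none
Why: acid hydrolysis of the isopropylidene acetal, to which a PMB ether is stable; no bond at the stereocentre is broken.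

Step 3
Reactants: 3 (2S)-4-[(4-methoxybenzyl)oxy]butane-1,2-diol
Product: 4 (2S)-1-[(tert-butyldimethylsilyl)oxy]-4-[(4-methoxybenzyl)oxy]butan-2-ol
Conditions: TBSCl (1.05 equiv), imidazole, CH2Cl2, −20 to 0 °C
Reagents that add atoms: tert-butyldimethylsilyl chloride, CC(C)(C)[Si](C)(C)Cl
Why: silylation of a 1,2-diol with a bulky chlorosilane, which takes the primary hydroxyl on steric grounds and leaves the secondary carbinol free.

Step 4
Reactants: 4 (2S)-1-[(tert-butyldimethylsilyl)oxy]-4-[(4-methoxybenzyl)oxy]butan-2-ol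
Product: 5 (2S)-1-[(tert-butyldimethylsilyl)oxy]-4-[(4-methoxybenzyl)oxy]butan-2-yl trifluoromethanesulfonate
Conditions: Tf2O, 2,6-lutidine, CH2Cl2, −78 °C; used crude
Reagents that add atoms: trifluoromethanesulfonic anhydride, FC(F)(F)S(=O)(=O)OS(=O)(=O)C(F)(F)F
Why: O-sulfonylation forms only the O–S bond, so the configuration is retained; the hindered base and low temperature keep the secondary triflate from ionising or eliminating.

Step 5
Reactants: 6 2,3-dimethylbut-2-ene
Product: 7 2-methoxyprop-2-yl hydroperoxide
Conditions: O3, CH2Cl2/MeOH, −78 °C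
Reagents that add atoms: ozone, [O-][O+]=O; methanol, CO
Why: ozonolysis in methanol, in which the primary ozonide splits into acetone and acetone O-oxide and methanol traps the carbonyl oxide as the α-methoxy hydroperoxide.

Step 6
Reactants: 5 (2S)-1-[(tert-butyldimethylsilyl)oxy]-4-[(4-methoxybenzyl)oxy]butan-2-yl trifluoromethanesulfonate; 7 2-methoxyprop-2-yl hydroperoxide
Product: 8 (2R)-1-[(tert-butyldimethylsilyl)oxy]-4-[(4-methoxybenzyl)oxy]-2-[(2-methoxypropan-2-yl)peroxy]butane
Conditions: 7 (2 equiv), KOtBu (1.5 equiv), THF, 0 °C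
Reagents that add atoms: none
Why: SN2 alkylation of a potassium alkylperoxide (an α-effect nucleophile of low basicity) by a secondary triflate, a known way to dialkyl peroxides; backside attack inverts the carbinol carbon and sets the (R) centre that becomes C3.

Step 7
Reactants: 8 (2R)-1-[(tert-butyldimethylsilyl)oxy]-4-[(4-methoxybenzyl)oxy]-2-[(2-methoxypropan-2-yl)peroxy]butane
Product: 9 (2R)-4-[(4-methoxybenzyl)oxy]-2-[(2-methoxypropan-2-yl)peroxy]butan-1-ol
Conditions: TBAF, AcOH, THF, 0 °C to rt
Reagents that add atoms: none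
Why: fluoride desilylation, buffered with acetic acid so that the freed oxygen stays protonated and attacks neither the O–O bond nor the perketal carbon; the perketal and the PMB ether are inert to fluoride.

Step 8
Reactants: 9 (2R)-4-[(4-methoxybenzyl)oxy]-2-[(2-methoxypropan-2-yl)peroxy]butan-1-ol
Product: 10 (2R)-4-[(4-methoxybenzyl)oxy]-2-[(2-methoxypropan-2-yl)peroxy]butanal
Conditions: Dess–Martin periodinane, NaHCO3, CH2Cl2, 0 °C; used at once
Reagents that add atoms: none
Why: Dess–Martin oxidation at buffered neutral pH should give the aldehyde without enolising the α-peroxy centre and without the acid that would strip the perketal.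

Step 9
Reactants: 10 (2R)-4-[(4-methoxybenzyl)oxy]-2-[(2-methoxypropan-2-yl)peroxy]butanal
Product: 11 (3R)-5-[(4-methoxybenzyl)oxy]-3-[(2-methoxypropan-2-yl)peroxy]pent-1-ene
Conditions: Ph3PCH3Br, KHMDS, THF, 0 °C; then 10, −78 to 0 °C
Reagents that add atoms: methyltriphenylphosphonium bromide, C[P+](c1ccccc1)(c1ccccc1)c1ccccc1.[Br-]
Why: Wittig methylenation with the salt-free ylide, an olefination known for perketal-protected α-peroxy aldehydes; carbonyl addition at −78 °C should outrun enolisation, so the (R) centre is carried through unchanged.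

Step 10
Reactants: 11 (3R)-5-[(4-methoxybenzyl)oxy]-3-[(2-methoxypropan-2-yl)peroxy]pent-1-ene
Product: 12 (3R)-3-hydroperoxy-5-[(4-methoxybenzyl)oxy]pent-1-ene
Conditions: AcOH/THF/H2O (4:2:1), BHT (trace), rt; used promptly
Reagents that add atoms: none
Why: acid hydrolysis of the 2-methoxyprop-2-yl peroxyketal frees the hydroperoxide without touching the C–O bond of the stereocentre; the radical inhibitor holds back the allylic hydroperoxide (Schenck) rearrangement.

Step 11
Reactants: 13 methoxyallene (1-methoxypropa-1,2-diene); 14 tert-butyl(4-iodobutoxy)dimethylsilane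
Product: 16 tert-butyl[(5-methoxyhepta-5,6-dien-1-yl)oxy]dimethylsilane, via 1-lithio-1-methoxyallene 15 (not isolated)
Conditions: n-BuLi, THF, −40 °C; then 14, −40 °C to rt
Reagents that add atoms: none
Why: lithiation of methoxyallene at its oxygen-bearing carbon followed by SN2 alkylation with a primary iodide, the standard entry to 1-alkyl-1-methoxyallenes.

Step 12
Reactants: 16 tert-butyl[(5-methoxyhepta-5,6-dien-1-yl)oxy]dimethylsilane
Product: 17 tert-butyl[(5,5-dimethoxyhept-6-en-1-yl)oxy]dimethylsilane
Conditions: MeOH (5 equiv), PPTS (cat.), CH2Cl2, 0 °C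
Reagents that add atoms: methanol, CO
Why: acid-catalysed addition of an alcohol to an alkoxyallene: protonation of the central allene carbon gives a vinyl-substituted oxocarbenium ion that methanol captures at the oxygen-bearing carbon, so the enone dimethyl ketal forms without a free vinyl ketone ever being exposed to conjugate addition of methanol.

Step 13
Reactants: 12 (3R)-3-hydroperoxy-5-[(4-methoxybenzyl)oxy]pent-1-ene; 17 tert-butyl[(5,5-dimethoxyhept-6-en-1-yl)oxy]dimethylsilane
Product: 18 tert-butyl{[5-methoxy-5-({(3R)-5-[(4-methoxybenzyl)oxy]pent-1-en-3-yl}peroxy)hept-6-en-1-yl]oxy}dimethylsilane, both epimers at the ketal carbon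
Conditions: PPTS (cat.), 5 Å molecular sieves, CH2Cl2, 0 °C to rt; 17 in excess
Reagents that add atoms: none
Why: acid-catalysed exchange of one ketal methoxy group for a hydroperoxide (trans-peroxyketalisation), in which the oxocarbenium ion from 17 is captured by the hydroperoxide oxygen at the carbon of highest positive charge while the sieves take up methanol; the ketal centre forms unselectively and C3 is not involved.

Step 14
Reactants: 18 tert-butyl{[5-methoxy-5-({(3R)-5-[(4-methoxybenzyl)oxy]pent-1-en-3-yl}peroxy)hept-6-en-1-yl]oxy}dimethylsilane, both epimers at the ketal carbon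
Product: 19 (3R)-6-{4-[(tert-butyldimethylsilyl)oxy]butyl}-6-methoxy-3-{2-[(4-methoxybenzyl)oxy]ethyl}-3,6-dihydro-1,2-dioxine, both C6 epimers
Conditions: RuCl2(=CHPh)(PCy3)(H2IMes) (second-generation Grubbs catalyst, 5 mol %), CH2Cl2 (5 mM), 40 °C
Reagents that add atoms: none
Why: The ruthenium benzylidene exchanges onto the less hindered C3 vinyl group, the new alkylidene adds to the vinyl group on the ketal carbon by [2+2] cycloaddition, and cycloreversion of the ruthenacyclobutane releases the C4=C5 alkene and a ruthenium methylidene that carries the cycle on with loss of ethylene. The closest known reaction type is ring-closing metathesis of dienes tethered through a dialkyl peroxide or through an allylic acetal oxygen, both of which give six-membered unsaturated heterocycles with this class of catalyst. The 3,6-dihydro-1,2-dioxine ring closes as a six-membered ring by intramolecular alkene metathesis between two terminal vinyl groups, with O1–O2, O2–C3 and O1–C6 already present. No stereocentre is formed: C3 was set in step 6 and is untouched under these neutral, base-free conditions, and C6 is carried as both epimers until step 19. The step needs the carbene to react with the two alkenes and not with the O–O bond, and it must not isomerise the allylic peroxide; ruthenium carbenes do not cleave dialkyl peroxides, both alkenes are monosubstituted and terminal, and high dilution together with the ease of six-membered closure should suppress oligomers.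

Step 15
Reactants: 19 (3R)-6-{4-[(tert-butyldimethylsilyl)oxy]butyl}-6-methoxy-3-{2-[(4-methoxybenzyl)oxy]ethyl}-3,6-dihydro-1,2-dioxine, both C6 epimers
Product: 20 (3S)-6-{4-[(tert-butyldimethylsilyl)oxy]butyl}-6-methoxy-3-{2-[(4-methoxybenzyl)oxy]ethyl}-1,2-dioxane, both C6 epimers
Conditions: KO2CN=NCO2K, AcOH, CH2Cl2, 0 °C to rt
Reagents that add atoms: none
Why: diimide reduction, a concerted syn transfer of H2 from HN=NH that saturates C4=C5 and leaves the O–O bond, which catalytic hydrogenation would cleave, untouched; no stereocentre is formed.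

Step 16
Reactants: 20 (3S)-6-{4-[(tert-butyldimethylsilyl)oxy]butyl}-6-methoxy-3-{2-[(4-methoxybenzyl)oxy]ethyl}-1,2-dioxane, both C6 epimers
Product: 21 (3S)-6-(4-hydroxybutyl)-6-methoxy-3-{2-[(4-methoxybenzyl)oxy]ethyl}-1,2-dioxane, both C6 epimers
Conditions: TBAF, AcOH, THF, 0 °C to rt
Reagents that add atoms: none
Why: fluoride desilylation under buffered conditions that are not acidic enough to ionise the ketal, so the freed hydroxyl should not close onto C6 as a spiroketal.

Step 17
Reactants: 21 (3S)-6-(4-hydroxybutyl)-6-methoxy-3-{2-[(4-methoxybenzyl)oxy]ethyl}-1,2-dioxane, both C6 epimers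
Product: 22 (3S)-6-methoxy-3-{2-[(4-methoxybenzyl)oxy]ethyl}-6-(4-oxobutyl)-1,2-dioxane, both C6 epimers
Conditions: Dess–Martin periodinane, NaHCO3, CH2Cl2, 0 °C
Reagents that add atoms: none
Why: Dess–Martin oxidation of the primary alcohol under bicarbonate buffer, which removes the hydroxyl before any acid can bring about spiroketalisation and leaves peroxide and PMB ether alone.

Step 18
Reactants: 22 (3S)-6-methoxy-3-{2-[(4-methoxybenzyl)oxy]ethyl}-6-(4-oxobutyl)-1,2-dioxane, both C6 epimers
Product: 23 (3S)-6-methoxy-3-{2-[(4-methoxybenzyl)oxy]ethyl}-6-(pent-4-yn-1-yl)-1,2-dioxane, both C6 epimers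
Conditions: dimethyl (1-diazo-2-oxopropyl)phosphonate, K2CO3, MeOH, 0 °C to rt
Reagents that add atoms: dimethyl (1-diazo-2-oxopropyl)phosphonate, COP(=O)(OC)C(=[N+]=[N-])C(C)=O
Why: Seyferth–Gilbert homologation in the Ohira–Bestmann form; carbonate in methanol is too weak a base to attack the unactivated C3–H of the dialkyl peroxide.

Step 19
Reactants: 23 (3S)-6-methoxy-3-{2-[(4-methoxybenzyl)oxy]ethyl}-6-(pent-4-yn-1-yl)-1,2-dioxane, both C6 epimers
Product: 24 (3S,6R)-6-methoxy-3-{2-[(4-methoxybenzyl)oxy]ethyl}-6-(pent-4-yn-1-yl)-1,2-dioxane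
Conditions: TsOH·H2O (cat.), MeOH, rt
Reagents that add atoms: methanol, CO
Why: acid-catalysed ketal exchange with the solvent equilibrates C6 under thermodynamic control; the chair with axial methoxy (anomeric effect) and both carbon chains equatorial is the epimer with methoxy cis to the C3 side chain, which is (3S,6R), and with no free hydroxyl left in the molecule both epimers should converge on it.

Step 20
Reactants: 25 undec-1-yne
Product: 27 (E)-1-iodoundec-1-ene, via alkenylzirconocene chloride 26 (not isolated)
Conditions: Cp2Zr(H)Cl, THF, rt; then I2, 0 °C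
Reagents that add atoms: iodine, II
Why: hydrozirconation adds Zr–H syn across the alkyne with zirconium on the terminal carbon, and iodinolysis of the C–Zr bond with retention should give the (E)-iodide alone.

Step 21
Reactants: 24 (3S,6R)-6-methoxy-3-{2-[(4-methoxybenzyl)oxy]ethyl}-6-(pent-4-yn-1-yl)-1,2-dioxane; 27 (E)-1-iodoundec-1-ene
Product: 28 (3S,6R)-6-[(6E)-hexadec-6-en-4-yn-1-yl]-6-methoxy-3-{2-[(4-methoxybenzyl)oxy]ethyl}-1,2-dioxane
Conditions: Pd(PPh3)4 (5 mol %), CuI (10 mol %), i-Pr2NH, THF, rt
Reagents that add atoms: none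
Why: Sonogashira coupling (oxidative addition of the vinyl iodide to zerovalent palladium, transmetalation from the copper acetylide, reductive elimination) with retention of the (E) geometry; such couplings are known to leave 1,2-dioxanes intact, and the C3–H is not activated towards the amine while the side chain is still an ether.

Step 22
Reactants: 28 (3S,6R)-6-[(6E)-hexadec-6-en-4-yn-1-yl]-6-methoxy-3-{2-[(4-methoxybenzyl)oxy]ethyl}-1,2-dioxane
Product: 29 2-[(3S,6R)-6-[(6E)-hexadec-6-en-4-yn-1-yl]-6-methoxy-1,2-dioxan-3-yl]ethan-1-ol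
Conditions: DDQ, CH2Cl2/pH 7 phosphate buffer, 0 °C
Reagents that add atoms: none
Why: oxidative cleavage of the PMB ether by DDQ (benzylic hydride abstraction, then hydrolysis of the oxocarbenium ion) under buffered neutral conditions that should leave enyne, peroxide and ketal alone.

Step 23
Reactants: 29 2-[(3S,6R)-6-[(6E)-hexadec-6-en-4-yn-1-yl]-6-methoxy-1,2-dioxan-3-yl]ethan-1-ol
Product: 31 2-[(3S,6R)-6-[(6E)-hexadec-6-en-4-yn-1-yl]-6-methoxy-1,2-dioxan-3-yl]acetic acid (the target), via aldehyde 30 (not isolated)
Conditions: TEMPO (cat.), PhI(OAc)2, MeCN/pH 7 phosphate buffer, rt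
Reagents that add atoms: water, O
Why: oxoammonium (TEMPO) oxidation of the primary alcohol to the aldehyde and, through its hydrate, on to the acid; the medium is neutral and base-free, so the β-peroxy carbonyl compounds should not open by retro-oxa-Michael elimination.

**Compound list**

1 | 2-[(4S)-2,2-dimethyl-1,3-dioxolan-4-yl]ethan-1-ol | CC1(C)OC[C@H](CCO)O1 | starting material
2 | (4S)-4-{2-[(4-methoxybenzyl)oxy]ethyl}-2,2-dimethyl-1,3-dioxolane | CC1(C)OC[C@H](CCOCc2ccc(OC)cc2)O1 | intermediate
3 | (2S)-4-[(4-methoxybenzyl)oxy]butane-1,2-diol | OC[C@@H](O)CCOCc1ccc(OC)cc1 | intermediate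
4 | (2S)-1-[(tert-butyldimethylsilyl)oxy]-4-[(4-methoxybenzyl)oxy]butan-2-ol | CC(C)(C)[Si](C)(C)OC[C@@H](O)CCOCc1ccc(OC)cc1 | intermediate
5 | (2S)-1-[(tert-butyldimethylsilyl)oxy]-4-[(4-methoxybenzyl)oxy]butan-2-yl trifluoromethanesulfonate | CC(C)(C)[Si](C)(C)OC[C@@H](OS(=O)(=O)C(F)(F)F)CCOCc1ccc(OC)cc1 | intermediate
6 | 2,3-dimethylbut-2-ene | CC(C)=C(C)C | starting material
7 | 2-methoxyprop-2-yl hydroperoxide | COC(C)(C)OO | intermediate
8 | (2R)-1-[(tert-butyldimethylsilyl)oxy]-4-[(4-methoxybenzyl)oxy]-2-[(2-methoxypropan-2-yl)peroxy]butane | CC(C)(C)[Si](C)(C)OC[C@H](OOC(C)(C)OC)CCOCc1ccc(OC)cc1 | intermediate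
9 | (2R)-4-[(4-methoxybenzyl)oxy]-2-[(2-methoxypropan-2-yl)peroxy]butan-1-ol | OC[C@H](OOC(C)(C)OC)CCOCc1ccc(OC)cc1 | intermediate
10 | (2R)-4-[(4-methoxybenzyl)oxy]-2-[(2-methoxypropan-2-yl)peroxy]butanal | O=C[C@H](OOC(C)(C)OC)CCOCc1ccc(OC)cc1 | intermediate
11 | (3R)-5-[(4-methoxybenzyl)oxy]-3-[(2-methoxypropan-2-yl)peroxy]pent-1-ene | C=C[C@H](OOC(C)(C)OC)CCOCc1ccc(OC)cc1 | intermediate
12 | (3R)-3-hydroperoxy-5-[(4-methoxybenzyl)oxy]pent-1-ene | C=C[C@H](OO)CCOCc1ccc(OC)cc1 | intermediate
13 | methoxyallene (1-methoxypropa-1,2-diene) | COC=C=C | starting material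
14 | tert-butyl(4-iodobutoxy)dimethylsilane | CC(C)(C)[Si](C)(C)OCCCCI | starting material
15 | 1-lithio-1-methoxyallene | [Li]C(OC)=C=C | intermediate
16 | tert-butyl[(5-methoxyhepta-5,6-dien-1-yl)oxy]dimethylsilane | C=C=C(OC)CCCCO[Si](C)(C)C(C)(C)C | intermediate
17 | tert-butyl[(5,5-dimethoxyhept-6-en-1-yl)oxy]dimethylsilane | C=CC(OC)(OC)CCCCO[Si](C)(C)C(C)(C)C | intermediate
18 | tert-butyl{[5-methoxy-5-({(3R)-5-[(4-methoxybenzyl)oxy]pent-1-en-3-yl}peroxy)hept-6-en-1-yl]oxy}dimethylsilane, both epimers at the ketal carbon | C=C[C@@H](CCOCc1ccc(OC)cc1)OOC(OC)(C=C)CCCCO[Si](C)(C)C(C)(C)C | intermediate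
19 | (3R)-6-{4-[(tert-butyldimethylsilyl)oxy]butyl}-6-methoxy-3-{2-[(4-methoxybenzyl)oxy]ethyl}-3,6-dihydro-1,2-dioxine, both C6 epimers | CC(C)(C)[Si](C)(C)OCCCCC1(OC)C=C[C@@H](CCOCc2ccc(OC)cc2)OO1 | intermediate
20 | (3S)-6-{4-[(tert-butyldimethylsilyl)oxy]butyl}-6-methoxy-3-{2-[(4-methoxybenzyl)oxy]ethyl}-1,2-dioxane, both C6 epimers | CC(C)(C)[Si](C)(C)OCCCCC1(OC)CC[C@@H](CCOCc2ccc(OC)cc2)OO1 | intermediate
21 | (3S)-6-(4-hydroxybutyl)-6-methoxy-3-{2-[(4-methoxybenzyl)oxy]ethyl}-1,2-dioxane, both C6 epimers | OCCCCC1(OC)CC[C@@H](CCOCc2ccc(OC)cc2)OO1 | intermediate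
22 | (3S)-6-methoxy-3-{2-[(4-methoxybenzyl)oxy]ethyl}-6-(4-oxobutyl)-1,2-dioxane, both C6 epimers | O=CCCCC1(OC)CC[C@@H](CCOCc2ccc(OC)cc2)OO1 | intermediate
23 | (3S)-6-methoxy-3-{2-[(4-methoxybenzyl)oxy]ethyl}-6-(pent-4-yn-1-yl)-1,2-dioxane, both C6 epimers | C#CCCCC1(OC)CC[C@@H](CCOCc2ccc(OC)cc2)OO1 | intermediate
24 | (3S,6R)-6-methoxy-3-{2-[(4-methoxybenzyl)oxy]ethyl}-6-(pent-4-yn-1-yl)-1,2-dioxane | C#CCCC[C@]1(OC)CC[C@@H](CCOCc2ccc(OC)cc2)OO1 | intermediate
25 | undec-1-yne | CCCCCCCCCC#C | starting material
26 | chlorobis(cyclopentadienyl)[(E)-undec-1-en-1-yl]zirconium | CCCCCCCCC/C=C/[Zr](Cl)(C1C=CC=C1)C1C=CC=C1 | intermediate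
27 | (E)-1-iodoundec-1-ene | CCCCCCCCC/C=C/I | intermediate
28 | (3S,6R)-6-[(6E)-hexadec-6-en-4-yn-1-yl]-6-methoxy-3-{2-[(4-methoxybenzyl)oxy]ethyl}-1,2-dioxane | CCCCCCCCC/C=C/C#CCCC[C@]1(OC)CC[C@@H](CCOCc2ccc(OC)cc2)OO1 | intermediate
29 | 2-[(3S,6R)-6-[(6E)-hexadec-6-en-4-yn-1-yl]-6-methoxy-1,2-dioxan-3-yl]ethan-1-ol | CCCCCCCCC/C=C/C#CCCC[C@]1(OC)CC[C@@H](CCO)OO1 | intermediate
30 | 2-[(3S,6R)-6-[(6E)-hexadec-6-en-4-yn-1-yl]-6-methoxy-1,2-dioxan-3-yl]acetaldehyde | CCCCCCCCC/C=C/C#CCCC[C@]1(OC)CC[C@@H](CC=O)OO1 | intermediate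
31 | 2-[(3S,6R)-6-[(6E)-hexadec-6-en-4-yn-1-yl]-6-methoxy-1,2-dioxan-3-yl]acetic acid | CCCCCCCCC/C=C/C#CCCC[C@]1(OC)CC[C@@H](CC(=O)O)OO1 | target

**Step count**

Total: 23 steps. Longest linear sequence: 19 steps (steps 1–4, 6–10, 13–19, 21–23).

**Steps most likely to fail**

Step 13. The hydroperoxide may capture the vinyl-substituted oxocarbenium ion at its far alkene terminus (allylic transposition to an enol ether), the exchange may stall at an unfavourable equilibrium, or the acid may start Hock-type cleavage of the allylic hydroperoxide. The fallback sets out from hydroperoxide 12 and allenyl ether 16 instead of ketal 17. The O–H of 12 would be added across the enol-ether double bond of 16 under PPTS in CH2Cl2 at 0 °C, the way alcohols are known to add to alkoxyallenes, though this has no direct precedent with a hydroperoxide. This reaches the same oxocarbenium ion but sets no methanol free, so there is no equilibrium to drive and the acid loading and time can be kept minimal. It comes back to the route at 18 and makes no compound outside the list (F0).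

Step 9. The basic ylide may enolise the α-peroxy aldehyde, leading to loss of configuration at the peroxide-bearing carbon or to Kornblum–DeLaMare-type cleavage of the O–O bond. The fallback sets out from aldehyde 10 and replaces the Wittig reaction by a Peterson olefination. Addition of the non-basic organocerium reagent from Me3SiCH2MgCl and CeCl3 in THF at −78 °C would give the β-hydroxysilane F1 (both carbinol epimers). Syn elimination of silanolate with KH in THF at 0 °C would then give the terminal alkene; since the aldehyde is gone by then, the base meets no enolisable centre. It comes back to the route at 11.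

Step 6. The potassium peroxide may act as a base on the very reactive secondary triflate (E2 elimination towards either neighbour), or the triflate may decompose before substitution. The fallback sets out from alcohol 4 and brings the peroxide oxygen in as hydrogen peroxide itself on a more stable sulfonate. MsCl and Et3N would give the mesylate F2. Displacement with H2O2 and KOH in aqueous methanol, a known inverting route to secondary hydroperoxides, would give the hydroperoxide F3. Capping F3 with 2-methoxypropene and PPTS in CH2Cl2 would give the perketal. It comes back to the route at 8.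

**Further compounds**

F0 | step 13 | none | none
F1 | step 9 | (2RS,3R)-5-[(4-methoxybenzyl)oxy]-3-[(2-methoxypropan-2-yl)peroxy]-1-(trimethylsilyl)pentan-2-ol | C[Si](C)(C)CC(O)[C@H](OOC(C)(C)OC)CCOCc1ccc(OC)cc1
F2 | step 6 | (2S)-1-[(tert-butyldimethylsilyl)oxy]-4-[(4-methoxybenzyl)oxy]butan-2-yl methanesulfonate | CC(C)(C)[Si](C)(C)OC[C@@H](OS(C)(=O)=O)CCOCc1ccc(OC)cc1
F3 | step 6 | tert-butyl{[(2R)-2-hydroperoxy-4-[(4-methoxybenzyl)oxy]butyl]oxy}dimethylsilane | CC(C)(C)[Si](C)(C)OC[C@H](OO)CCOCc1ccc(OC)cc1
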